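**Plan** (labdane numbering; target = (4R,5R,9S,10R,13S)-18-acetoxylabd-8(17)-en-15-oic acid, CH2OAc equatorial on C4)
Cuts, in retrosynthetic order: the O-acetyl and silyl groups; C8=C17 (Wittig); C10–C20 (angular methyl via a 1,10-cyclopropane); C5–C6 and C8–C9 together (ring B, with acrolein as C6–C7–C8); C9–C10 (Negishi); C4–C19 (conjugate methylation).
Forward: ring A comes first from methyl 3-oxocyclohex-1-ene-1-carboxylate; the chain C9/C11–C16 from (S)-citronellic acid is joined at C9–C10; ring B then closes in one operation by a Me2AlCl-promoted ene/type 2 carbonyl-ene [3+3] annulation with acrolein.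
Enabling feature: in the 20-nor precursor the ring A alkene C5=C10 with its allylic C9H2 is an ene triad (H–C9–C10=C5) that can bond at both ends, C5 and C9, to the two electrophilic termini of acrolein. The acrolein oxygen lands on C8, the ring B carbon that carries the exocyclic methylene, and, being axial and syn to C10, it then steers the C20 carbon to the β face.
Stereochemistry: C4 from catalyst-controlled conjugate addition; C13 from the chiral pool; C5 from C4 (enophile anti to CH2OSi); C9 and C8 from the chair of the second ene (C9 secured again by equilibration at the 8-ketone); C10 from the 8β-OH-directed cyclopropanation.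

Key step: step 8

Assumption: in step 4 the enantiomer of the chiral NHC ligand is the one that delivers methyl to the face giving (R)-C4; the sense of induction would be confirmed on the first run, the antipodal ligand giving the other enantiomer.

Step 1
Reactants: 1 (S)-citronellic acid [(3S)-3,7-dimethyloct-6-enoic acid]
Product: 2 2-(trimethylsilyl)ethyl (3S)-3,7-dimethyloct-6-enoate
Conditions: Me3SiCH2CH2OH, DCC, DMAP (cat.), CH2Cl2, 0 °C → rt
Reagents that add atoms: 2-(trimethylsilyl)ethanol, C[Si](C)(C)CCO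
Why: Steglich esterification of an unhindered acid leaves the stereocentre (the future C13, from the chiral pool) untouched, and the 2-(trimethylsilyl)ethyl (TMSE) ester is chosen because fluoride can later free the acid beside an acetate and a 1,1-disubstituted alkene.

Step 2
Reactants: 2 2-(trimethylsilyl)ethyl (3S)-3,7-dimethyloct-6-enoate
Product: 4 2-(trimethylsilyl)ethyl (3S)-6-hydroxy-3-methylhexanoate, via aldehyde 3 (not isolated)
Conditions: O3, CH2Cl2/MeOH, −78 °C; then NaBH4, −78 → 0 °C
Reagents that add atoms: ozone, [O-][O+]=O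
Why: Ozonolysis of the trisubstituted alkene with reductive borohydride work-up should give the primary alcohol (the future C9) through aldehyde 3, the ester being inert to NaBH4 at 0 °C.

Step 3
Reactants: 4 2-(trimethylsilyl)ethyl (3S)-6-hydroxy-3-methylhexanoate
Product: 5 2-(trimethylsilyl)ethyl (3S)-6-iodo-3-methylhexanoate
Conditions: PPh3, I2, imidazole, CH2Cl2, 0 °C → rt
Reagents that add atoms: iodine, II
Why: Appel-type iodination converts the primary alcohol into the iodide by SN2 displacement of the oxyphosphonium group, remote from the stereocentre.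

Step 4
Reactants: 6 methyl 3-oxocyclohex-1-ene-1-carboxylate
Product: 8 methyl (1R)-1-methyl-3-{[(trifluoromethyl)sulfonyl]oxy}cyclohex-2-ene-1-carboxylate, via zinc enolate 7 (not isolated)
Conditions: Me2Zn, (CuOTf)2·C6H6 (cat.), chiral sulfonate-bearing imidazolinium salt (NHC precursor, cat.), Et2O, −30 °C; then Tf2O, −78 → 0 °C
Reagents that add atoms: dimethylzinc, C[Zn]C; trifluoromethanesulfonic anhydride, O=S(=O)(OS(=O)(=O)C(F)(F)F)C(F)(F)F
Why: Copper/NHC-catalysed asymmetric conjugate addition of a dialkylzinc to a β-carboalkoxy cyclohexenone delivers methyl (C19) to the ester-bearing carbon and so sets the quaternary C4 (R) under catalyst control, and O-triflation of the zinc enolate fixes the double bond regiospecifically at C5=C10.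

Step 5
Reactants: 8 methyl (1R)-1-methyl-3-{[(trifluoromethyl)sulfonyl]oxy}cyclohex-2-ene-1-carboxylate
Product: 9 (3R)-3-(hydroxymethyl)-3-methylcyclohex-1-en-1-yl trifluoromethanesulfonate
Conditions: iBu2AlH, CH2Cl2, −78 → 0 °C; aq. potassium sodium tartrate
Reagents that add atoms: none
Why: Hydride reduction of the hindered ester with iBu2AlH gives the neopentyl alcohol (the future C18) at a temperature at which an enol triflate is inert, and C4 is not touched.

Step 6
Reactants: 9 (3R)-3-(hydroxymethyl)-3-methylcyclohex-1-en-1-yl trifluoromethanesulfonate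
Product: 10 (3R)-3-methyl-3-({[tri(propan-2-yl)silyl]oxy}methyl)cyclohex-1-en-1-yl trifluoromethanesulfonate
Conditions: iPr3SiOTf, 2,6-lutidine, CH2Cl2, 0 °C
Reagents that add atoms: triisopropylsilyl trifluoromethanesulfonate, CC(C)[Si](OS(=O)(=O)C(F)(F)F)(C(C)C)C(C)C
Why: Silylation with the reactive silyl triflate gives a TIPS ether that makes CH2OSi clearly the larger group on C4 (the basis of the facial control in step 8) and that withstands Lewis acid, zinc carbenoid and hydrogenation.

Step 7
Reactants: 5 2-(trimethylsilyl)ethyl (3S)-6-iodo-3-methylhexanoate; 10 (3R)-3-methyl-3-({[tri(propan-2-yl)silyl]oxy}methyl)cyclohex-1-en-1-yl trifluoromethanesulfonate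
Product: 12 2-(trimethylsilyl)ethyl (3S)-3-methyl-6-[(3R)-3-methyl-3-({[tri(propan-2-yl)silyl]oxy}methyl)cyclohex-1-en-1-yl]hexanoate, via alkylzinc iodide 11 (not isolated)
Conditions: Zn dust, LiCl, THF, 40 °C; then 10, Pd(dppf)Cl2 (cat.), THF, 50 °C
Reagents that add atoms: none
Why: Zinc insertion into the primary iodide (ester tolerated) and Negishi sp3–sp2 coupling with the enol triflate should form the C9–C10 bond with the alkene held at C5=C10, the bidentate phosphine suppressing β-hydride elimination and no stereocentre being formed.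

Step 8
Reactants: 12 2-(trimethylsilyl)ethyl (3S)-3-methyl-6-[(3R)-3-methyl-3-({[tri(propan-2-yl)silyl]oxy}methyl)cyclohex-1-en-1-yl]hexanoate; 13 acrolein (prop-2-enal)
Product: 15 2-(trimethylsilyl)ethyl (13S)-8β-hydroxy-18-[(triisopropylsilyl)oxy]-17,20-dinorlabd-1(10)-en-15-oate, via ene adduct aldehyde 14 (not isolated)
Conditions: 13 (2 equiv), Me2AlCl (3 equiv), CH2Cl2, −78 → 0 °C
Reagents that add atoms: none
Why: Acrolein bound to Me2AlCl reacts as enophile with the trisubstituted C5=C10 alkene of ring A, C6 bonding to C5 while a hydrogen moves from C9 to C7, which gives the (E)-C9=C10 alkylidene aldehyde 14; its Al-bound C8 carbonyl then adds to C9 in an intramolecular type 2 carbonyl-ene reaction (hydrogen from C1 to oxygen), closing ring B and leaving the C1=C10 alkene and an aluminium alkoxide that loses methane. The closest known reaction type is the Lewis acid-promoted sequential ene/ene [3+3] annulation of trisubstituted and 1,1-disubstituted alkenes with acrolein or methyl vinyl ketone. Ring B (C5–C6–C7–C8–C9–C10) closes in the type 2 mode (carbonyl tethered through C5–C6–C7 to the central carbon C10 of the ene unit C9=C10–C1–H) through a chair in which the carbonyl oxygen is axial, the only orientation from which it reaches the allylic hydrogen on C1. C5 is controlled by the neighbouring quaternary C4, the enophile approaching anti to the bulky CH2OTIPS group so that C6 ends cis to the C4 methyl; C9 is controlled by the E geometry of the alkylidene (C11 turned away from C5 by allylic strain, hence equatorial and H9 cis to H5); C8 is controlled by the axial-oxygen chair, which places the hydroxyl β, trans-diaxial to H9. The step needs bonding at C5 and not C10, hydrogen abstraction from C9 and not C1 in the first ene, and ene collapse instead of chloride capture: the first follows from positive charge developing at the more substituted C10, the second from the preference for the alkyl group syn to the vinylic hydrogen, and the third from Me2AlCl being a proton scavenger as well as a Lewis acid.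

Step 9
Reactants: 15 2-(trimethylsilyl)ethyl (13S)-8β-hydroxy-18-[(triisopropylsilyl)oxy]-17,20-dinorlabd-1(10)-en-15-oate
Product: 17 2-(trimethylsilyl)ethyl (13S)-8β-hydroxy-1β,10β-methano-18-[(triisopropylsilyl)oxy]-17,20-dinorlabdan-15-oate, via zinc alkoxide 16 (not isolated)
Conditions: Et2Zn, CH2I2, CH2Cl2, 0 °C → rt
Reagents that add atoms: diiodomethane, ICI
Why: In this hydroxyl-directed Simmons–Smith cyclopropanation the zinc alkoxide of the axial 8β-hydroxyl, which sits syn-1,3 to the β lobe of C10, should deliver CH2 (the future C20) to the β face of the electron-rich C1=C10 alkene and thereby set C10.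

Step 10
Reactants: 17 2-(trimethylsilyl)ethyl (13S)-8β-hydroxy-1β,10β-methano-18-[(triisopropylsilyl)oxy]-17,20-dinorlabdan-15-oate
Product: 18 2-(trimethylsilyl)ethyl (13S)-8β-hydroxy-18-[(triisopropylsilyl)oxy]-17-norlabdan-15-oate
Conditions: H2 (3 atm), PtO2, AcOH, rt
Reagents that add atoms: none
Why: Catalytic hydrogenolysis of a fused cyclopropane cleaves the least substituted and most accessible bond (C1–C20, opposite the quaternary C10), a classical angular-methyl synthesis, so C20 should become the 10β-methyl group with C10 already fixed and no other reducible group present.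

Step 11
Reactants: 18 2-(trimethylsilyl)ethyl (13S)-8β-hydroxy-18-[(triisopropylsilyl)oxy]-17-norlabdan-15-oate
Product: 19 2-(trimethylsilyl)ethyl (13S)-8-oxo-18-[(triisopropylsilyl)oxy]-17-norlabdan-15-oate
Conditions: Dess–Martin periodinane, CH2Cl2, rt
Reagents that add atoms: none
Why: Dess–Martin oxidation turns the hindered axial alcohol into the 8-ketone under non-basic conditions, and C9, now epimerisable, rests in (or can be equilibrated to) the equatorial side-chain configuration.

Step 12
Reactants: 19 2-(trimethylsilyl)ethyl (13S)-8-oxo-18-[(triisopropylsilyl)oxy]-17-norlabdan-15-oate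
Product: 20 2-(trimethylsilyl)ethyl (13S)-18-[(triisopropylsilyl)oxy]labd-8(17)-en-15-oate
Conditions: Ph3PCH3Br, KOtBu, THF, 0 °C → reflux
Reagents that add atoms: methyltriphenylphosphonium bromide, C[P+](c1ccccc1)(c1ccccc1)c1ccccc1.[Br-]
Why: Wittig methylenation of the 8-ketone is the standard entry to the 8(17)-exocyclic alkene of labdanes, the basic medium can only hold C9 in its more stable equatorial configuration, and the non-stabilised ylide leaves the ester alone.

Step 13
Reactants: 20 2-(trimethylsilyl)ethyl (13S)-18-[(triisopropylsilyl)oxy]labd-8(17)-en-15-oate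
Product: 21 (13S)-18-hydroxylabd-8(17)-en-15-oic acid
Conditions: Bu4NF, THF, rt → 40 °C; aq. NH4Cl
Reagents that add atoms: none
Why: Fluoride should cleave both the neopentyl TIPS ether and the TMSE ester (β-silyl fragmentation to ethene) in one operation without acid or strong base, so the exocyclic alkene stays in place.

Step 14
Reactants: 21 (13S)-18-hydroxylabd-8(17)-en-15-oic acid
Product: 23 (13S)-18-acetoxylabd-8(17)-en-15-oic acid, via mixed anhydride 22 (not isolated)
Conditions: Ac2O, pyridine, DMAP (cat.), CH2Cl2, rt; then H2O, rt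
Reagents that add atoms: acetic anhydride, CC(=O)OC(C)=O; water, O
Why: Pyridine/DMAP acetylation esterifies the primary C18 alcohol, while the carboxylic acid forms only a labile mixed anhydride that water hydrolyses back, so the acetoxy acid should result.

**Compound list**
1 | (S)-citronellic acid, (3S)-3,7-dimethyloct-6-enoic acid | CC(C)=CCC[C@H](C)CC(=O)O | starting material
2 | 2-(trimethylsilyl)ethyl (3S)-3,7-dimethyloct-6-enoate | CC(C)=CCC[C@H](C)CC(=O)OCC[Si](C)(C)C | intermediate
3 | 2-(trimethylsilyl)ethyl (3S)-3-methyl-6-oxohexanoate | O=CCC[C@H](C)CC(=O)OCC[Si](C)(C)C | intermediate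
4 | 2-(trimethylsilyl)ethyl (3S)-6-hydroxy-3-methylhexanoate | OCCC[C@H](C)CC(=O)OCC[Si](C)(C)C | intermediate
5 | 2-(trimethylsilyl)ethyl (3S)-6-iodo-3-methylhexanoate | ICCC[C@H](C)CC(=O)OCC[Si](C)(C)C | intermediate
6 | methyl 3-oxocyclohex-1-ene-1-carboxylate | COC(=O)C1=CC(=O)CCC1 | starting material
7 | methylzinc enolate of methyl (1R)-1-methyl-3-oxocyclohexane-1-carboxylate (O–Zn on C10, C5=C10) | C[Zn]OC1=C[C@](C)(C(=O)OC)CCC1 | intermediate
8 | methyl (1R)-1-methyl-3-{[(trifluoromethyl)sulfonyl]oxy}cyclohex-2-ene-1-carboxylate | O=S(=O)(OC1=C[C@](C)(C(=O)OC)CCC1)C(F)(F)F | intermediate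
9 | (3R)-3-(hydroxymethyl)-3-methylcyclohex-1-en-1-yl trifluoromethanesulfonate | O=S(=O)(OC1=C[C@](C)(CO)CCC1)C(F)(F)F | intermediate
10 | (3R)-3-methyl-3-({[tri(propan-2-yl)silyl]oxy}methyl)cyclohex-1-en-1-yl trifluoromethanesulfonate | O=S(=O)(OC1=C[C@](C)(CO[Si](C(C)C)(C(C)C)C(C)C)CCC1)C(F)(F)F | intermediate
11 | {(4S)-4-methyl-6-oxo-6-[2-(trimethylsilyl)ethoxy]hexyl}zinc iodide | I[Zn]CCC[C@H](C)CC(=O)OCC[Si](C)(C)C | intermediate
12 | 2-(trimethylsilyl)ethyl (3S)-3-methyl-6-[(3R)-3-methyl-3-({[tri(propan-2-yl)silyl]oxy}methyl)cyclohex-1-en-1-yl]hexanoate | C[C@@H](CCCC1=C[C@](C)(CO[Si](C(C)C)(C(C)C)C(C)C)CCC1)CC(=O)OCC[Si](C)(C)C | intermediate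
13 | acrolein (prop-2-enal) | C=CC=O | starting material
14 | 2-(trimethylsilyl)ethyl (3S,6E)-3-methyl-6-[(2R,3R)-3-methyl-2-(3-oxopropyl)-3-({[tri(propan-2-yl)silyl]oxy}methyl)cyclohexylidene]hexanoate | O=CCC[C@H]1[C@](C)(CO[Si](C(C)C)(C(C)C)C(C)C)CCC/C1=C\CC[C@H](C)CC(=O)OCC[Si](C)(C)C | intermediate
15 | 2-(trimethylsilyl)ethyl (13S)-8β-hydroxy-18-[(triisopropylsilyl)oxy]-17,20-dinorlabd-1(10)-en-15-oate (5α-H; 9α-H; 4β-methyl) | O[C@H]1CC[C@H]2[C@](C)(CO[Si](C(C)C)(C(C)C)C(C)C)CCC=C2[C@H]1CC[C@H](C)CC(=O)OCC[Si](C)(C)C | intermediate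
16 | ethylzinc 8β-alkoxide of 15 | CC[Zn]O[C@H]1CC[C@H]2[C@](C)(CO[Si](C(C)C)(C(C)C)C(C)C)CCC=C2[C@H]1CC[C@H](C)CC(=O)OCC[Si](C)(C)C | intermediate
17 | 2-(trimethylsilyl)ethyl (13S)-8β-hydroxy-1β,10β-methano-18-[(triisopropylsilyl)oxy]-17,20-dinorlabdan-15-oate (the methano carbon is the future C20) | O[C@H]1CC[C@H]2[C@](C)(CO[Si](C(C)C)(C(C)C)C(C)C)CC[C@H]3C[C@]32[C@H]1CC[C@H](C)CC(=O)OCC[Si](C)(C)C | intermediate
18 | 2-(trimethylsilyl)ethyl (13S)-8β-hydroxy-18-[(triisopropylsilyl)oxy]-17-norlabdan-15-oate | O[C@H]1CC[C@H]2[C@](C)(CO[Si](C(C)C)(C(C)C)C(C)C)CCC[C@]2(C)[C@H]1CC[C@H](C)CC(=O)OCC[Si](C)(C)C | intermediate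
19 | 2-(trimethylsilyl)ethyl (13S)-8-oxo-18-[(triisopropylsilyl)oxy]-17-norlabdan-15-oate | O=C1CC[C@H]2[C@](C)(CO[Si](C(C)C)(C(C)C)C(C)C)CCC[C@]2(C)[C@H]1CC[C@H](C)CC(=O)OCC[Si](C)(C)C | intermediate
20 | 2-(trimethylsilyl)ethyl (13S)-18-[(triisopropylsilyl)oxy]labd-8(17)-en-15-oate | C=C1CC[C@H]2[C@](C)(CO[Si](C(C)C)(C(C)C)C(C)C)CCC[C@]2(C)[C@H]1CC[C@H](C)CC(=O)OCC[Si](C)(C)C | intermediate
21 | (13S)-18-hydroxylabd-8(17)-en-15-oic acid | C=C1CC[C@H]2[C@](C)(CO)CCC[C@]2(C)[C@H]1CC[C@H](C)CC(=O)O | intermediate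
22 | acetic (13S)-18-acetoxylabd-8(17)-en-15-oic anhydride | C=C1CC[C@H]2[C@](C)(COC(C)=O)CCC[C@]2(C)[C@H]1CC[C@H](C)CC(=O)OC(C)=O | intermediate
23 | (13S)-18-acetoxylabd-8(17)-en-15-oic acid, (3S)-5-[(1S,4aR,5R,8aR)-5-(acetoxymethyl)-5,8a-dimethyl-2-methylidenedecahydronaphthalen-1-yl]-3-methylpentanoic acid | C=C1CC[C@H]2[C@](C)(COC(C)=O)CCC[C@]2(C)[C@H]1CC[C@H](C)CC(=O)O | target

**Totals.** 14 steps in all; longest linear sequence 11 steps (6 → 23 through steps 4–14; the branch from 1 through steps 1–3 and 7–14 is equally long).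

**Steps most likely to fail**

Step 8. The intermolecular ene at C5 is next to the quaternary C4 and may be too slow against acrolein oligomerisation; it may also take the ring hydrogen on C1 instead of that on C9 (leading to a bridged isomer), or show weak facial selectivity at C5, which cannot be corrected later. Fallback, from 12 back to 14: the first C–C bond is made with the smallest and most reactive enophile, formaldehyde (paraformaldehyde, Me2AlCl, CH2Cl2, 0 °C), which should give the C5-hydroxymethyl (E)-alkylidene alcohol F1. Dess–Martin oxidation then gives the β,γ-unsaturated aldehyde F2, Wittig reaction with Ph3P=CHCHO the (E)-enal F3, and conjugate reduction with [CuH(PPh3)]6 the aldehyde 14. There the route is rejoined, 14 being closed to 15 with Me2AlCl as a separate intramolecular type 2 carbonyl-ene reaction.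

Step 9. Direction by the homoallylic hydroxyl may be too weak against the congestion of the β face by the axial C19 methyl, so that the carbenoid attacks from the α face or the reaction stalls; the regiochemistry of the cyclopropane hydrogenolysis in step 10 carries a related risk. Fallback, from 15 back to 19, bypassing steps 9–11: Dess–Martin oxidation gives the β,γ-unsaturated 8-ketone F4, and DBU moves the alkene into conjugation to give the 9(10)-en-8-one F5. Corey–Bakshi–Shibata reduction (oxazaborolidine antipode chosen for the 8β-alcohol, BH3·SMe2) gives the allylic alcohol F6, whose hydroxyl directs the Simmons–Smith reaction (Et2Zn, CH2I2) more strongly, to the 9β,10β-methano alcohol F7. Dess–Martin oxidation gives the cyclopropyl ketone F8, and SmI2 (THF/MeOH) should cleave the C9–C20 bond that overlaps with the carbonyl π system, which makes the 10β-methyl group and, after protonation of C9 to the equatorial side chain, ketone 19.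

Step 4. Enantiofacial control on this particular β-carboalkoxy enone may be incomplete, or 1,2-addition may compete. Fallback, from 6 back to 9: the same conjugate methylation run without chiral ligand (Me2Zn, (CuOTf)2·C6H6, P(OEt)3, then Tf2O) passes through the racemic methylzinc enolate F9 to the racemic enol triflate ester F10, and iBu2AlH reduction gives the racemic alcohol F11. Its enantiomers are separated by preparative chromatography on a chiral stationary phase, the (R)-enantiomer being 9.

**Further compounds**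
F1 | step 8 | 2-(trimethylsilyl)ethyl (3S,6E)-6-[(2R,3R)-2-(hydroxymethyl)-3-methyl-3-({[tri(propan-2-yl)silyl]oxy}methyl)cyclohexylidene]-3-methylhexanoate | OC[C@H]1[C@](C)(CO[Si](C(C)C)(C(C)C)C(C)C)CCC/C1=C\CC[C@H](C)CC(=O)OCC[Si](C)(C)C
F2 | step 8 | 2-(trimethylsilyl)ethyl (3S,6E)-6-[(2R,3R)-2-formyl-3-methyl-3-({[tri(propan-2-yl)silyl]oxy}methyl)cyclohexylidene]-3-methylhexanoate | O=C[C@H]1[C@](C)(CO[Si](C(C)C)(C(C)C)C(C)C)CCC/C1=C\CC[C@H](C)CC(=O)OCC[Si](C)(C)C
F3 | step 8 | 2-(trimethylsilyl)ethyl (3S,6E)-3-methyl-6-[(2R,3R)-3-methyl-2-[(1E)-3-oxoprop-1-en-1-yl]-3-({[tri(propan-2-yl)silyl]oxy}methyl)cyclohexylidene]hexanoate | O=C/C=C/[C@H]1[C@](C)(CO[Si](C(C)C)(C(C)C)C(C)C)CCC/C1=C\CC[C@H](C)CC(=O)OCC[Si](C)(C)C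
F4 | step 9 | 2-(trimethylsilyl)ethyl (13S)-8-oxo-18-[(triisopropylsilyl)oxy]-17,20-dinorlabd-1(10)-en-15-oate | O=C1CC[C@H]2[C@](C)(CO[Si](C(C)C)(C(C)C)C(C)C)CCC=C2[C@H]1CC[C@H](C)CC(=O)OCC[Si](C)(C)C
F5 | step 9 | 2-(trimethylsilyl)ethyl (13S)-8-oxo-18-[(triisopropylsilyl)oxy]-17,20-dinorlabd-9(10)-en-15-oate | O=C1CC[C@H]2[C@](C)(CO[Si](C(C)C)(C(C)C)C(C)C)CCCC2=C1CC[C@H](C)CC(=O)OCC[Si](C)(C)C
F6 | step 9 | 2-(trimethylsilyl)ethyl (13S)-8β-hydroxy-18-[(triisopropylsilyl)oxy]-17,20-dinorlabd-9(10)-en-15-oate | O[C@H]1CC[C@H]2[C@](C)(CO[Si](C(C)C)(C(C)C)C(C)C)CCCC2=C1CC[C@H](C)CC(=O)OCC[Si](C)(C)C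
F7 | step 9 | 2-(trimethylsilyl)ethyl (13S)-8β-hydroxy-9β,10β-methano-18-[(triisopropylsilyl)oxy]-17,20-dinorlabdan-15-oate | O[C@H]1CC[C@H]2[C@](C)(CO[Si](C(C)C)(C(C)C)C(C)C)CCC[C@@]23C[C@@]13CC[C@H](C)CC(=O)OCC[Si](C)(C)C
F8 | step 9 | 2-(trimethylsilyl)ethyl (13S)-9β,10β-methano-8-oxo-18-[(triisopropylsilyl)oxy]-17,20-dinorlabdan-15-oate | O=C1CC[C@H]2[C@](C)(CO[Si](C(C)C)(C(C)C)C(C)C)CCC[C@@]23C[C@@]13CC[C@H](C)CC(=O)OCC[Si](C)(C)C
F9 | step 4 | racemic methylzinc enolate of methyl 1-methyl-3-oxocyclohexane-1-carboxylate | C[Zn]OC1=CC(C)(C(=O)OC)CCC1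
F10 | step 4 | racemic methyl 1-methyl-3-{[(trifluoromethyl)sulfonyl]oxy}cyclohex-2-ene-1-carboxylate | COC(=O)C1(C)C=C(OS(=O)(=O)C(F)(F)F)CCC1
F11 | step 4 | racemic 3-(hydroxymethyl)-3-methylcyclohex-1-en-1-yl trifluoromethanesulfonate | OCC1(C)C=C(OS(=O)(=O)C(F)(F)F)CCC1
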